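**Retrosynthesis**
1. The target is an unsymmetrical curcuminoid, made by a boron-mediated aldol condensation of ether-aldehyde **23** with p-coumaroylacetone **26**.
2. In **23**, the aryl allyl ether comes from Pd-catalysed allylic etherification of vanillin (net retention) on a cyclohexenyl carbonate. The isobutenyl ketone comes from an aldehyde plus isobutenyl Grignard, then oxidation.
3. The side-chain methyl stereocentre comes from Ru–BINAP hydrogenation of an (E)-allylic alcohol. That alcohol is built from a methyl ketone, which comes from Wacker oxidation of a vinyl group.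
4. The only carbocycle is made first, by oxidative dearomatisation of 4-methoxy-2-methylphenol to a quinone monoketal. Rh/diene vinylation sets the ring carbon that carries the side chain. A ketoreductase sets the C–OH next to C(Me)=. Ketal hydrolysis followed by Luche reduction sets the second ring carbinol.
5. The two aryl rings (vanillin, 4-hydroxybenzaldehyde) are already present in the building blocks.

Assumptions:
- Numbered compounds are substrates, building blocks and intermediates. Simple reagents are named in the steps.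
- The β-diketone is formed as its keto/enol mixture and is drawn as the enol, as in the target.
- Chiral catalysts (diene ligand, BINAP, KRED) are chosen as the enantiomer or variant that gives the configurations listed.

---

## Route

**Step 1**
Reactants: **1** 4-methoxy-2-methylphenol
Product: **2** 4,4-dimethoxy-2-methylcyclohexa-2,5-dien-1-one
Conditions: PhI(OAc)2, MeOH, 0 °C → rt
Reagents that add atoms: methanol, CO
Why: Hypervalent-iodine oxidative dearomatisation of a 4-methoxyphenol, trapped by MeOH, gives the quinone monoketal. It is achiral but has two enantiotopic faces for the next step.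

**Step 2**
Reactants: **2**; **3** potassium vinyltrifluoroborate
Product: **4** (5R)-5-ethenyl-4,4-dimethoxy-2-methylcyclohex-2-en-1-one
Conditions: [RhCl(C2H4)2]2, chiral diene L* (Ph-bod* type), KOH (aq), dioxane/H2O, 50 °C
Reagents that add atoms: none beyond reactant **3**
Why: Rh-catalysed asymmetric 1,4-addition (Hayashi–Miyaura) goes to the unsubstituted enone, which is more reactive than the α-methyl enone. The chiral diene fixes the face and sets the first stereocentre (C5, R), the ring carbon that will carry the side chain.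

**Step 3**
Reactant: **4**
Product: **5** (1S,5R)-5-ethenyl-4,4-dimethoxy-2-methylcyclohex-2-en-1-ol
Conditions: ketoreductase (KRED, an oxidoreductase) from a screening panel, NADP+ (cat.), iPrOH 10% v/v, KPi pH 7.0, DMSO 5%, 30 °C
Reagents that add atoms: none
Why: Enzymatic 1,2-reduction of the enone C=O with catalyst-controlled facial selectivity gives the (1S) allylic alcohol, trans to the vinyl group. The neutral buffer leaves the ketal and alkene untouched.

**Step 4**
Reactant: **5**
Product: **6** triisopropyl{[(1S,5R)-5-ethenyl-4,4-dimethoxy-2-methylcyclohex-2-en-1-yl]oxy}silane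
Conditions: TIPSCl, imidazole, DMF, 60 °C
Reagents that add atoms: TIPSCl, CC(C)[Si](Cl)(C(C)C)C(C)C
Why: Silylation under non-acidic conditions protects the carbinol and leaves the acid-sensitive ketal intact. No stereocentre is touched.

**Step 5**
Reactant: **6**
Product: **7** (4S,6R)-6-ethenyl-3-methyl-4-[(triisopropylsilyl)oxy]cyclohex-2-en-1-one
Conditions: PPTS, acetone/H2O 9:1, 50 °C
Reagents that add atoms: water, O
Why: Mild acid hydrolysis of the allylic dimethyl ketal gives the γ-silyloxy enone. An α′-epimerisation at C6 would only funnel to the thermodynamic trans(4,6) isomer, which is the one needed.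

**Step 6**
Reactant: **7**
Product: **8** (1R,4S,6R)-6-ethenyl-3-methyl-4-[(triisopropylsilyl)oxy]cyclohex-2-en-1-ol
Conditions: NaBH4, CeCl3·7H2O, MeOH, −78 → −40 °C
Reagents that add atoms: none
Why: Luche 1,2-reduction. The C3-methyl forces OTIPS pseudo-axial and the vinyl group pseudo-equatorial. Axial hydride attack then gives the equatorial alcohol, trans to vinyl and cis to OTIPS, which sets the Ca carbinol. Any minor epimer is removed by chromatography.

**Step 7**
Reactant: **8**
Product: **9** tert-butyl{[(1R,4S,6R)-6-ethenyl-3-methyl-4-(TIPSoxy)cyclohex-2-en-1-yl]oxy}dimethylsilane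
Conditions: TBSOTf, 2,6-lutidine, CH2Cl2, −78 → 0 °C
Reagents that add atoms: TBSOTf, CC(C)(C)[Si](C)(C)OS(=O)(=O)C(F)(F)F
Why: The hindered secondary alcohol is protected as a TBS ether, which can later be removed selectively in the presence of TIPS. The ketal is gone, so the triflate is safe.

**Step 8**
Reactant: **9**
Product: **10** 1-[(1S,2S,5S)-2-(TBSoxy)-4-methyl-5-(TIPSoxy)cyclohex-3-en-1-yl]ethan-1-one
Conditions: PdCl2 (10 mol%), CuCl, O2 (1 atm), DMF/H2O 7:1, 25 °C
Reagents that add atoms: water, O
Why: Wacker oxidation is Markovnikov-selective for the terminal vinyl group. The hindered trisubstituted ring alkene does not react. The CIP labels change only because of new substituent priorities. The spatial arrangement is unchanged.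

**Step 9**
Reactants: **10**; **11** triethyl phosphonoacetate, CCOC(=O)CP(=O)(OCC)OCC
Product: **12** ethyl (2E)-3-[(1R,2S,5S)-2-(TBSoxy)-4-methyl-5-(TIPSoxy)cyclohex-3-en-1-yl]but-2-enoate
Conditions: NaH, THF, 0 → 50 °C
Reagents that add atoms: none beyond reactant **11**
Why: Horner–Wadsworth–Emmons olefination of the methyl ketone is E-selective (about 5:1). The Z isomer is removed by chromatography. The ring stereocentres stay in the thermodynamic trans arrangement.

**Step 10**
Reactant: **12**
Product: **13** (2E)-3-[(1R,2S,5S)-2-(TBSoxy)-4-methyl-5-(TIPSoxy)cyclohex-3-en-1-yl]but-2-en-1-ol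
Conditions: DIBAL-H (2.5 equiv), CH2Cl2, −78 °C
Reagents that add atoms: none
Why: DIBAL reduces the ester to the allylic alcohol, a geraniol-type substrate for directed hydrogenation. The silyl ethers survive.

**Step 11**
Reactant: **13**
Product: **14** (3S)-3-[(1R,2R,5S)-2-(TBSoxy)-4-methyl-5-(TIPSoxy)cyclohex-3-en-1-yl]butan-1-ol
Conditions: H2 (100 atm), Ru(OAc)2[(S)-BINAP] (1 mol%), MeOH, 30 °C
Reagents that add atoms: none
Why: Noyori hydroxyl-directed asymmetric hydrogenation of the (E)-trisubstituted allylic alcohol. The catalyst controls the face and sets the side-chain methyl centre (S). The ring alkene has no directing group and is untouched. I assign (S) by analogy with geraniol giving (R)-citronellol under (S)-BINAP; the CIP label flips because the ring carbon outranks CH2CH2OH here.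

**Step 12**
Reactant: **14**
Product: **15** (3S)-3-[(1R,2R,5S)-2-(TBSoxy)-4-methyl-5-(TIPSoxy)cyclohex-3-en-1-yl]butanal
Conditions: Dess–Martin periodinane, NaHCO3, CH2Cl2, 0 °C → rt
Reagents that add atoms: none
Why: Dess–Martin oxidation of the primary alcohol. The new aldehyde is β to the methyl stereocentre, so there is no epimerisation risk.

**Step 13**
Reactants: **15**; **16** 2-methylprop-1-enylmagnesium bromide, CC(C)=C[Mg]Br
Product: **17** (6S)-6-[(1R,2R,5S)-2-(TBSoxy)-4-methyl-5-(TIPSoxy)cyclohex-3-en-1-yl]-2-methylhept-2-en-4-ol (epimeric at C4)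
Conditions: THF, −78 → 0 °C
Reagents that add atoms: none beyond reactant **16**
Why: Grignard addition to the aldehyde. The new carbinol centre is destroyed in the next step, so its configuration does not matter.

**Step 14**
Reactant: **17**
Product: **18** (6S)-6-[(1R,2R,5S)-2-(TBSoxy)-4-methyl-5-(TIPSoxy)cyclohex-3-en-1-yl]-2-methylhept-2-en-4-one
Conditions: MnO2 (excess), CH2Cl2, rt
Reagents that add atoms: none
Why: MnO2 selectively oxidises the allylic secondary alcohol to the isobutenyl (turmerone-type) enone. The silyl ethers are inert to it.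

**Step 15**
Reactant: **18**
Product: **19** (6S)-6-[(1R,2R,5S)-2-hydroxy-4-methyl-5-(TIPSoxy)cyclohex-3-en-1-yl]-2-methylhept-2-en-4-one
Conditions: HF·pyridine, pyridine, THF, 0 °C → rt
Reagents that add atoms: none
Why: Secondary allylic TBS ether is cleaved selectively, while the more hindered TIPS ether remains. The enone and ketone are unaffected.

**Step 16**
Reactant: **19**
Product: **20** methyl (1R,4S,6R)-3-methyl-6-[(2S)-6-methyl-4-oxohept-5-en-2-yl]-4-(TIPSoxy)cyclohex-2-en-1-yl carbonate
Conditions: ClCO2Me, pyridine, DMAP (cat.), CH2Cl2, 0 °C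
Reagents that add atoms: methyl chloroformate, COC(=O)Cl
Why: Acylation converts the alcohol into an allylic carbonate, a good Pd(0) leaving group. No stereocentre changes.

**Step 17**
Reactants: **20**; **21** vanillin, COc1cc(C=O)ccc1O
Product: **22** 4-{[(1R,4S,6R)-3-methyl-6-[(2S)-6-methyl-4-oxohept-5-en-2-yl]-4-(TIPSoxy)cyclohex-2-en-1-yl]oxy}-3-methoxybenzaldehyde
Conditions: Pd(PPh3)4 (5 mol%), THF, 50 °C
Reagents that add atoms: none beyond reactant **21**
Why: Tsuji–Trost allylic etherification. Pd(0) ionises anti to the carbonate. The phenoxide then attacks the π-allyl at the less hindered secondary terminus (not the tertiary one) from the face opposite Pd. The double inversion gives net retention, so the aryl ether sits trans to the side chain and cis to OTIPS, as required. The ring-bound electrophile bearing vanillin directly keeps the aldehyde untouched.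

**Step 18**
Reactant: **22**
Product: **23** 4-{[(1R,4S,6R)-4-hydroxy-3-methyl-6-[(2S)-6-methyl-4-oxohept-5-en-2-yl]cyclohex-2-en-1-yl]oxy}-3-methoxybenzaldehyde
Conditions: TBAF/AcOH (1:1), THF, 0 → 25 °C
Reagents that add atoms: none
Why: Buffered fluoride removes the secondary TIPS ether without enolising the enone or aldehyde. The free allylic alcohol is now present for the final coupling.

**Step 19** (parallel branch)
Reactants: **24** 4-hydroxybenzaldehyde, O=Cc1ccc(O)cc1; **25** pentane-2,4-dione, CC(=O)CC(C)=O
Product: **26** (E)-6-(4-hydroxyphenyl)hex-5-ene-2,4-dione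
Conditions: B2O3, B(OBu)3, n-BuNH2 (cat.), EtOAc, 40 → 80 °C; then 0.4 M HCl, 60 °C
Reagents that add atoms: none beyond reactants **24** and **25**
Why: Pabon boron-complex Knoevenagel condensation at the acetyl methyl of the boron-protected diketone. Excess **25** suppresses bis-condensation. The precious aldehyde **23** is used only in the last step.

**Step 20**
Reactants: **23**; **26**
Product: **27** Demethoxybisabolocurcumin ether (target)
Conditions: **26**, B2O3, EtOAc, 40 °C; then **23**, B(OBu)3, n-BuNH2 (cat.), 80 °C; then 0.4 M HCl, 60 °C, 30 min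
Reagents that add atoms: none beyond the reactants
Why: Pabon condensation of the acetyl CH3 of the boron complex of **26** with the aryl aldehyde builds the E-enone and gives the unsymmetrical curcuminoid. All ring and side-chain stereocentres are unaffected.

---

## Compound list

| No. | Name | SMILES | Role |
|---|---|---|---|
| 1 | 4-methoxy-2-methylphenol | COc1ccc(O)c(C)c1 | starting material |
| 2 | 4,4-dimethoxy-2-methylcyclohexa-2,5-dien-1-one | COC1(OC)C=CC(=O)C(C)=C1 | intermediate |
| 3 | potassium vinyltrifluoroborate | C=C[B-](F)(F)F.[K+] | starting material |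
| 4 | (5R)-5-ethenyl-4,4-dimethoxy-2-methylcyclohex-2-en-1-one | O=C1C(C)=CC(OC)(OC)[C@@H](C=C)C1 | intermediate |
| 5 | (1S,5R)-5-ethenyl-4,4-dimethoxy-2-methylcyclohex-2-en-1-ol | O[C@@H]1C(C)=CC(OC)(OC)[C@@H](C=C)C1 | intermediate |
| 6 | TIPS ether of 5 | CC(C)[Si](C(C)C)(C(C)C)O[C@@H]1C(C)=CC(OC)(OC)[C@@H](C=C)C1 | intermediate |
| 7 | (4S,6R)-6-ethenyl-3-methyl-4-(TIPSoxy)cyclohex-2-en-1-one | O=C1C=C(C)[C@@H](O[Si](C(C)C)(C(C)C)C(C)C)C[C@@H]1C=C | intermediate |
| 8 | (1R,4S,6R)-6-ethenyl-3-methyl-4-(TIPSoxy)cyclohex-2-en-1-ol | O[C@H]1C=C(C)[C@@H](O[Si](C(C)C)(C(C)C)C(C)C)C[C@@H]1C=C | intermediate |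
| 9 | TBS ether of 8 | CC(C)(C)[Si](C)(C)O[C@H]1C=C(C)[C@@H](O[Si](C(C)C)(C(C)C)C(C)C)C[C@@H]1C=C | intermediate |
| 10 | methyl ketone (1S,2S,5S) | CC(C)(C)[Si](C)(C)O[C@H]1C=C(C)[C@@H](O[Si](C(C)C)(C(C)C)C(C)C)C[C@@H]1C(C)=O | intermediate |
| 11 | triethyl phosphonoacetate | CCOC(=O)CP(=O)(OCC)OCC | starting material |
| 12 | (E)-enoate | CC(C)(C)[Si](C)(C)O[C@H]1C=C(C)[C@@H](O[Si](C(C)C)(C(C)C)C(C)C)C[C@@H]1/C(C)=C/C(=O)OCC | intermediate |
| 13 | (E)-allylic alcohol | CC(C)(C)[Si](C)(C)O[C@H]1C=C(C)[C@@H](O[Si](C(C)C)(C(C)C)C(C)C)C[C@@H]1/C(C)=C/CO | intermediate |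
| 14 | (3S)-butan-1-ol | CC(C)(C)[Si](C)(C)O[C@H]1C=C(C)[C@@H](O[Si](C(C)C)(C(C)C)C(C)C)C[C@@H]1[C@@H](C)CCO | intermediate |
| 15 | (3S)-butanal | CC(C)(C)[Si](C)(C)O[C@H]1C=C(C)[C@@H](O[Si](C(C)C)(C(C)C)C(C)C)C[C@@H]1[C@@H](C)CC=O | intermediate |
| 16 | 2-methylprop-1-enylmagnesium bromide | CC(C)=C[Mg]Br | starting material |
| 17 | heptenol (C4 epimers) | CC(C)(C)[Si](C)(C)O[C@H]1C=C(C)[C@@H](O[Si](C(C)C)(C(C)C)C(C)C)C[C@@H]1[C@@H](C)CC(O)C=C(C)C | intermediate |
| 18 | heptenone (bis-silyl) | CC(C)(C)[Si](C)(C)O[C@H]1C=C(C)[C@@H](O[Si](C(C)C)(C(C)C)C(C)C)C[C@@H]1[C@@H](C)CC(=O)C=C(C)C | intermediate |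
| 19 | Ca–OH, Cd–OTIPS enone | O[C@H]1C=C(C)[C@@H](O[Si](C(C)C)(C(C)C)C(C)C)C[C@@H]1[C@@H](C)CC(=O)C=C(C)C | intermediate |
| 20 | methyl carbonate | COC(=O)O[C@H]1C=C(C)[C@@H](O[Si](C(C)C)(C(C)C)C(C)C)C[C@@H]1[C@@H](C)CC(=O)C=C(C)C | intermediate |
| 21 | vanillin | COc1cc(C=O)ccc1O | starting material |
| 22 | aryl ether aldehyde (TIPS) | COc1cc(C=O)ccc1O[C@H]1C=C(C)[C@@H](O[Si](C(C)C)(C(C)C)C(C)C)C[C@@H]1[C@@H](C)CC(=O)C=C(C)C | intermediate |
| 23 | aryl ether aldehyde (free OH) | COc1cc(C=O)ccc1O[C@H]1C=C(C)[C@@H](O)C[C@@H]1[C@@H](C)CC(=O)C=C(C)C | intermediate |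
| 24 | 4-hydroxybenzaldehyde | O=Cc1ccc(O)cc1 | starting material |
| 25 | pentane-2,4-dione | CC(=O)CC(C)=O | starting material |
| 26 | (E)-6-(4-hydroxyphenyl)hex-5-ene-2,4-dione | CC(=O)CC(=O)/C=C/c1ccc(O)cc1 | intermediate |
| 27 | Demethoxybisabolocurcumin ether | COc1cc(/C=C/C(O)=C/C(=O)/C=C/c2ccc(O)cc2)ccc1O[C@H]1C=C(C)[C@@H](O)C[C@@H]1[C@@H](C)CC(=O)C=C(C)C | target |

---

**Total steps:** 20, of which step 19 is a parallel branch.
**Longest linear sequence:** 19 steps (steps 1–18, then step 20).

**Three steps most likely to fail**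

1. **Step 2 (Rh/diene vinylation next to the ketal).** Regioselectivity over the methyl-bearing enone, or ee, may be poor.
   *Fallback:* make racemic **4** by Cu-catalysed vinyl Grignard addition, then resolve by KRED kinetic resolution in step 3 (maximum 50% yield), or by lipase resolution after an achiral reduction.
2. **Step 11 (Ru–BINAP setting the side-chain methyl centre).** The diastereoselectivity is uncertain because the ring stereocentre sits directly next to the reacting alkene.
   *Fallback:* oxidise **13** to the (E)-enal with MnO2 and reduce it with an ene-reductase (Old Yellow Enzyme family) to give **15** directly under enzyme control.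
3. **Step 17 (Pd-catalysed etherification with retention).** Competing elimination to the diene, or loss of stereospecificity through Pd(0) exchange, could lower yield or selectivity.
   *Fallback:* reduce **7** with L-Selectride or a second KRED to the cis (up) alcohol. Then couple vanillin by Mitsunobu (DIAD or ADDP/PPh3 or PBu3), which inverts C–O and gives the same trans aryl ether.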